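**Plan**

1. Ring numbering: C1 (carries the exocyclic CH2), C2=C3 (E), C4 (gem-dimethyl), C5 (R, O-vanilloyl), C6, C7, C8(Me)=C9 (E), C10, C11. This eleven-membered carbocycle is the only non-aromatic ring.
2. The first cuts are the C5–O acyl bond and C1=CH2, which leads back to a C1 ketone. The ring then holds C1(=O)–C2=C3–C4(Me)2–C5(OH), a δ-hydroxy-γ,γ-dimethyl E-enone. This 1,5-oxygen pattern is that of a vinylogous aldol and allows the ring bond C4–C5 to be cut.
3. The open chain is cut at C10–C11 (β-keto ester alkylation) and at C6–C7 (Johnson–Claisen rearrangement).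
4. Forward: a C5–C10 bromo ester is joined to a C11–C4 β-keto ester whose C3=C4 alkene is kept out of conjugation, which directs enolisation to the C1(OSi)=C2–C3=C4 dienol ether. Ester-to-aldehyde reduction, closure of the ring, acylation, methylenation and phenol release follow.
5. Stereochemistry: C5 comes from the chiral boron Lewis acid in the ring closure (Si-face attack). E-C8=C9 comes from the chair Claisen transition state and E-C2=C3 from the s-trans diene.

Key step: step 9

Assumption: the sense of induction is extrapolated from intermolecular enol silane aldol additions promoted by tryptophan-derived oxazaborolidinones, where the (S)-promoter leaves the Re face of RCH2CHO open. The (R)-promoter is therefore specified. Both antipodes are accessible, and C5 would be checked on diastereomeric esters.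

Step 1
Reactants: 1 (tert-butyldimethylsilyloxy)acetaldehyde; 2 isopropenylmagnesium bromide
Product: 3 1-(tert-butyldimethylsilyloxy)-3-methylbut-3-en-2-ol (racemic)
Conditions: THF, −78 → 0 °C; aqueous work-up
Reagents that add atoms: none
Why: Grignard 1,2-addition to an unhindered α-silyloxy aldehyde; the racemic carbinol centre is erased in step 2.

Step 2
Reactants: 3 1-(tert-butyldimethylsilyloxy)-3-methylbut-3-en-2-ol; 4 trimethyl orthoacetate
Product: 6 methyl (E)-6-(tert-butyldimethylsilyloxy)-4-methylhex-4-enoate, via mixed ketene acetal 5 (not isolated)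
Conditions: 4 (excess), EtCO2H (cat.), xylene, 135 °C, MeOH distilled off
Reagents that add atoms: none
Why: Johnson–Claisen rearrangement, in which the chair transition state with CH2OTBS equatorial forms C6–C7 and should give the E-trisubstituted C8=C9 alkene.

Step 3
Reactants: 6 methyl (E)-6-(tert-butyldimethylsilyloxy)-4-methylhex-4-enoate
Product: 7 methyl (E)-6-bromo-4-methylhex-4-enoate
Conditions: Ph3PBr2, CH2Cl2, 0 °C → rt
Reagents that add atoms: dibromotriphenylphosphorane, BrP(Br)(c1ccccc1)(c1ccccc1)c1ccccc1
Why: Appel-type direct bromination of a primary allylic silyl ether through an oxyphosphonium ion and SN2 displacement, which leaves the ester and the alkene geometry untouched.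

Step 4
Reactants: 8 4-methylpent-3-enoic acid; 9 Meldrum's acid; 10 allyl alcohol
Product: 12 allyl 6-methyl-3-oxohept-5-enoate, via acyl Meldrum's acid 11 (not isolated)
Conditions: DCC, DMAP, CH2Cl2, 0 °C → rt; filter, aq KHSO4 wash, concentrate; then 10, toluene, 110 °C
Reagents that add atoms: none
Why: C-acylation of Meldrum's acid followed by thermal acylketene formation and trapping with the alcohol is the standard β-keto ester synthesis, and it is neutral enough to keep C3=C4 out of conjugation.

Step 5
Reactants: 12 allyl 6-methyl-3-oxohept-5-enoate; 7 methyl (E)-6-bromo-4-methylhex-4-enoate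
Product: 13 1-allyl 8-methyl (E)-5-methyl-2-(4-methylpent-3-enoyl)oct-4-enedioate (racemic at ring C11)
Conditions: NaH (1.0 equiv), THF, 0 °C; then 7, 0 °C → rt
Reagents that add atoms: none
Why: Acetoacetic-ester alkylation, in which one equivalent of base removes only the doubly activated C11 hydrogen and the primary allylic bromide reacts by SN2 at C10; the C11 centre is lost in step 6.

Step 6
Reactants: 13 1-allyl 8-methyl (E)-5-methyl-2-(4-methylpent-3-enoyl)oct-4-enedioate
Product: 15 methyl (E)-4,11-dimethyl-8-oxododeca-4,10-dienoate, via β-keto acid 14 (not isolated)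
Conditions: Pd(PPh3)4 (3 mol %), morpholine (2 equiv), THF, rt
Reagents that add atoms: none
Why: Tsuji–Trost-type deallylation (allyl transfer to morpholine) and spontaneous decarboxylation of the β-keto acid run close to neutrality, so the skipped C3=C4 enone and the methyl ester should survive.

Step 7
Reactants: 15 methyl (E)-4,11-dimethyl-8-oxododeca-4,10-dienoate
Product: 16 methyl (4E,8Z)-8-(tert-butyldimethylsilyloxy)-4,11-dimethyldodeca-4,8,10-trienoate
Conditions: TBSOTf (1.15 equiv), Et3N (2 equiv), CH2Cl2, −78 → −20 °C
Reagents that add atoms: tert-butyldimethylsilyl triflate, CC(C)(C)[Si](C)(C)OS(=O)(=O)C(F)(F)F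
Why: Soft enolisation (silyl triflate/tertiary amine): the C2 hydrogens lie between the carbonyl group and the C3=C4 alkene and are much more acidic than those at C11, so the through-conjugated dienol ether should form with the Z geometry usual for this method, whereas the conjugated enone isomer would be expected to enolise toward C11 under the same conditions.

Step 8
Reactants: 16 methyl (4E,8Z)-8-(tert-butyldimethylsilyloxy)-4,11-dimethyldodeca-4,8,10-trienoate
Product: 17 (4E,8Z)-8-(tert-butyldimethylsilyloxy)-4,11-dimethyldodeca-4,8,10-trienal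
Conditions: DIBAL-H (1.05 equiv), toluene, −78 °C; MeOH, then aq Rochelle salt
Reagents that add atoms: none
Why: Partial ester reduction through the aluminium hemiacetal, which persists at −78 °C, while the C1 ketone is masked as its silyl dienol ether.

Step 9
Reactants: 17 (4E,8Z)-8-(tert-butyldimethylsilyloxy)-4,11-dimethyldodeca-4,8,10-trienal
Product: 18 (2E,5R,8E)-5-hydroxy-4,4,8-trimethylcycloundeca-2,8-dien-1-one
Conditions: N-tosyl-D-tryptophan + PhBCl2, CH2Cl2, rt, then evaporation [(R)-B-phenyl oxazaborolidinone, 1.0 equiv]; i-PrOH (1.1 equiv), EtCN, −78 °C; 17 added by syringe pump (final ca. 1 mM); aq NaHCO3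
Reagents that add atoms: none
Why: Proposed new method: the boron Lewis acid binds the unbranched C5 aldehyde, C4 (the diene terminus carrying the largest HOMO coefficient of the Z-silyl dienol ether) attacks it through an open transition state, and 2-propanol removes the silyl group from the resulting silyloxyallyl cation, which unveils the C1 ketone in conjugation with the new C2=C3 bond. The closest known reaction types are the intermolecular oxazaborolidinone-promoted enantioselective vinylogous Mukaiyama aldol addition and the Lewis-acid-mediated intramolecular vinylogous aldol macrocyclisation; their union at a fully substituted γ-carbon is what has not been shown. The eleven-membered ring closes in an 11-exo-trig mode with respect to the C5=O bond, with both double bonds of the dienol ether ending inside the ring, and slow addition to a full equivalent of promoter keeps free 17 too dilute for intermolecular aldol addition. C5 is controlled by the promoter alone: the formyl C–H···O contact fixes the bound aldehyde, the indole of the (R)-configured ligand covers its Re face, and C4 therefore arrives on the Si face to give 5R. The step needs γ- over α-attack, which the substrate secures because C2 is flanked by the OTBS-bearing C1 and because bonding at C2 would have to build a nine-membered ring around the E-C8=C9 alkene. The E geometry of C2=C3 follows from the s-trans diene conformer, since the s-cis form suffers a clash between the inner C4 methyl group and the silyloxy group on C1.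

Step 10
Reactants: 19 vanillic acid
Product: 21 4-(tert-butyldimethylsilyloxy)-3-methoxybenzoic acid, via bis-silyl vanillate 20 (not isolated)
Conditions: TBSCl (2.5 equiv), imidazole, DMF, rt; then AcOH–THF–H2O, rt
Reagents that add atoms: tert-butyldimethylsilyl chloride, CC(C)(C)[Si](C)(C)Cl
Why: Persilylation followed by selective hydrolysis of the far more labile silyl ester, a routine way to mask only the phenol of a hydroxybenzoic acid.

Step 11
Reactants: 18 (2E,5R,8E)-5-hydroxy-4,4,8-trimethylcycloundeca-2,8-dien-1-one; 21 4-(tert-butyldimethylsilyloxy)-3-methoxybenzoic acid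
Product: 23 (2E,5R,8E)-4,4,8-trimethyl-1-oxocycloundeca-2,8-dien-5-yl 4-(tert-butyldimethylsilyloxy)-3-methoxybenzoate (ring numbering of the plan), via mixed anhydride 22 (not isolated)
Conditions: 21, 2,4,6-Cl3C6H2COCl, Et3N, toluene, rt; then 18, DMAP, toluene, rt → 50 °C
Reagents that add atoms: none
Why: Yamaguchi esterification, chosen for the neopentyl-type C5 carbinol; the C5–O bond is not broken so 5R is retained, and capping the hydroxyl before any strong base is used removes the path to retro-vinylogous aldol ring opening.

Step 12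
Reactants: 23 (2E,5R,8E)-4,4,8-trimethyl-1-oxocycloundeca-2,8-dien-5-yl 4-(tert-butyldimethylsilyloxy)-3-methoxybenzoate
Product: 24 (2E,5R,8E)-4,4,8-trimethyl-1-methylidenecycloundeca-2,8-dien-5-yl 4-(tert-butyldimethylsilyloxy)-3-methoxybenzoate
Conditions: Ph3PCH3Br, KHMDS, THF, 0 °C; then 23, −20 °C → rt
Reagents that add atoms: methyltriphenylphosphonium bromide, C[P+](c1ccccc1)(c1ccccc1)c1ccccc1.[Br-]
Why: Wittig methylenation, in which the unstabilised ylide adds 1,2 to the enone carbonyl far faster than to the hindered, electron-rich aryl ester, and neither C5 nor the two E alkenes are touched.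

Step 13
Reactants: 24 (2E,5R,8E)-4,4,8-trimethyl-1-methylidenecycloundeca-2,8-dien-5-yl 4-(tert-butyldimethylsilyloxy)-3-methoxybenzoate
Product: 25 (2E,5R,8E)-4,4,8-trimethyl-1-methylidenecycloundeca-2,8-dien-5-yl 4-hydroxy-3-methoxybenzoate (CNP0416843.1)
Conditions: TBAF, AcOH (1:1), THF, 0 °C
Reagents that add atoms: none
Why: Fluoride-induced cleavage of the aryl silyl ether, buffered with acetic acid so that phenoxide does not build up and the ester and the triene stay intact.

**Compound list**

1 | (tert-butyldimethylsilyloxy)acetaldehyde | O=CCO[Si](C)(C)C(C)(C)C | starting material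
2 | isopropenylmagnesium bromide | C=C(C)[Mg]Br | starting material
3 | 1-(tert-butyldimethylsilyloxy)-3-methylbut-3-en-2-ol (racemic) | C=C(C)C(O)CO[Si](C)(C)C(C)(C)C | intermediate
4 | trimethyl orthoacetate | CC(OC)(OC)OC | starting material
5 | 1-methoxyvinyl ether of 3 (mixed ketene acetal, not isolated) | C=C(OC)OC(CO[Si](C)(C)C(C)(C)C)C(C)=C | intermediate
6 | methyl (E)-6-(tert-butyldimethylsilyloxy)-4-methylhex-4-enoate | COC(=O)CC/C(C)=C/CO[Si](C)(C)C(C)(C)C | intermediate
7 | methyl (E)-6-bromo-4-methylhex-4-enoate | COC(=O)CC/C(C)=C/CBr | intermediate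
8 | 4-methylpent-3-enoic acid | CC(C)=CCC(=O)O | starting material
9 | Meldrum's acid (2,2-dimethyl-1,3-dioxane-4,6-dione) | CC1(C)OC(=O)CC(=O)O1 | starting material
10 | allyl alcohol | C=CCO | starting material
11 | 2,2-dimethyl-5-(4-methylpent-3-enoyl)-1,3-dioxane-4,6-dione (not isolated) | CC(C)=CCC(=O)C1C(=O)OC(C)(C)OC1=O | intermediate
12 | allyl 6-methyl-3-oxohept-5-enoate | C=CCOC(=O)CC(=O)CC=C(C)C | intermediate
13 | 1-allyl 8-methyl (E)-5-methyl-2-(4-methylpent-3-enoyl)oct-4-enedioate (racemic) | C=CCOC(=O)C(C/C=C(\C)CCC(=O)OC)C(=O)CC=C(C)C | intermediate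
14 | (E)-8-methoxy-5-methyl-2-(4-methylpent-3-enoyl)-8-oxooct-4-enoic acid (not isolated) | OC(=O)C(C/C=C(\C)CCC(=O)OC)C(=O)CC=C(C)C | intermediate
15 | methyl (E)-4,11-dimethyl-8-oxododeca-4,10-dienoate | COC(=O)CC/C(C)=C/CCC(=O)CC=C(C)C | intermediate
16 | methyl (4E,8Z)-8-(tert-butyldimethylsilyloxy)-4,11-dimethyldodeca-4,8,10-trienoate | COC(=O)CC/C(C)=C/CC/C(O[Si](C)(C)C(C)(C)C)=C/C=C(C)C | intermediate
17 | (4E,8Z)-8-(tert-butyldimethylsilyloxy)-4,11-dimethyldodeca-4,8,10-trienal | O=CCC/C(C)=C/CC/C(O[Si](C)(C)C(C)(C)C)=C/C=C(C)C | intermediate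
18 | (2E,5R,8E)-5-hydroxy-4,4,8-trimethylcycloundeca-2,8-dien-1-one | O=C1/C=C/C(C)(C)[C@H](O)CC/C(C)=C/CC1 | intermediate
19 | vanillic acid | COc1cc(C(=O)O)ccc1O | starting material
20 | tert-butyldimethylsilyl 4-(tert-butyldimethylsilyloxy)-3-methoxybenzoate (not isolated) | COc1cc(C(=O)O[Si](C)(C)C(C)(C)C)ccc1O[Si](C)(C)C(C)(C)C | intermediate
21 | 4-(tert-butyldimethylsilyloxy)-3-methoxybenzoic acid | COc1cc(C(=O)O)ccc1O[Si](C)(C)C(C)(C)C | intermediate
22 | 4-(tert-butyldimethylsilyloxy)-3-methoxybenzoic 2,4,6-trichlorobenzoic anhydride (not isolated) | COc1cc(C(=O)OC(=O)c2c(Cl)cc(Cl)cc2Cl)ccc1O[Si](C)(C)C(C)(C)C | intermediate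
23 | (2E,5R,8E)-4,4,8-trimethyl-1-oxocycloundeca-2,8-dien-5-yl 4-(tert-butyldimethylsilyloxy)-3-methoxybenzoate | O=C1/C=C/C(C)(C)[C@H](OC(=O)c2ccc(O[Si](C)(C)C(C)(C)C)c(OC)c2)CC/C(C)=C/CC1 | intermediate
24 | (2E,5R,8E)-4,4,8-trimethyl-1-methylidenecycloundeca-2,8-dien-5-yl 4-(tert-butyldimethylsilyloxy)-3-methoxybenzoate | C=C1/C=C/C(C)(C)[C@H](OC(=O)c2ccc(O[Si](C)(C)C(C)(C)C)c(OC)c2)CC/C(C)=C/CC1 | intermediate
25 | (2E,5R,8E)-4,4,8-trimethyl-1-methylidenecycloundeca-2,8-dien-5-yl 4-hydroxy-3-methoxybenzoate (CNP0416843.1) | C=C1/C=C/C(C)(C)[C@H](OC(=O)c2ccc(O)c(OC)c2)CC/C(C)=C/CC1 | target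

**Step count**

Total step count: 13. Longest linear sequence: 11 steps (1–3, 5–9, 11–13).

**Steps most likely to fail**

Step 9 (Proposed new method).
- **Risk:** Intermolecular aldol addition may outrun ring closure. The crowded C4 terminus may react too slowly, so that protodesilylation of the dienol ether takes over. Attack may occur through C2, or the promoter may discriminate poorly between the aldehyde faces in a macrocyclic transition state.
- **Fallback:** Ring closure and asymmetric induction are decoupled, using known chemistry only. The fallback sets out from 17 and comes back at 18. Aqueous HF in MeCN hydrolyses the dienol ether to the conjugated keto aldehyde (4E,9E)-4,11-dimethyl-8-oxododeca-4,9-dienal F1. Both carbonyl groups of F1 are complexed with aluminium tris(2,6-diphenylphenoxide) in toluene at −78 °C, and LiTMP is added under high dilution. This is the established intramolecular vinylogous aldol macrocyclisation. The aluminium pocket shields C11 and C2, so only the C4 hydrogen is removed and only C4 attacks. It should give racemic (2E,8E)-5-hydroxy-4,4,8-trimethylcycloundeca-2,8-dien-1-one F2. Esterification with (S)-O-methylmandelic acid (DCC, DMAP) and chromatography separates the (5R)-configured (S)-O-methylmandelate F3 from the (5S)-configured (S)-O-methylmandelate F4. Methanolysis of F3 (K2CO3, MeOH, 0 °C) returns 18.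

Step 12.
- **Risk:** The basic ylide may enolise the ketone at C11 instead of adding to it, or it may attack the aryl ester or the aryl silyl ether.
- **Fallback:** A two-stage Peterson olefination sets out from 23 and comes back at 25. Me3SiCH2MgCl with anhydrous CeCl3 (THF, −78 °C) adds 1,2 to the ketone to give the tertiary β-hydroxysilane (2E,5R,8E)-1-hydroxy-4,4,8-trimethyl-1-(trimethylsilylmethyl)cycloundeca-2,8-dien-5-yl 4-(tert-butyldimethylsilyloxy)-3-methoxybenzoate F5 (both C1 epimers). Aqueous HF in MeCN at 0 °C then triggers the silicon-directed elimination to the exocyclic methylene and cleaves the aryl silyl ether in the same operation.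

Step 8.
- **Risk:** The hemiacetal may collapse early, which leads to over-reduction. The dienol ether may also be hydrolysed during the aluminium work-up.
- **Fallback:** Full reduction followed by re-oxidation sets out from 16 and comes back at 17. DIBAL-H (2.5 equiv, CH2Cl2, −78 → 0 °C) gives (4E,8Z)-8-(tert-butyldimethylsilyloxy)-4,11-dimethyldodeca-4,8,10-trien-1-ol F6. A Parikh–Doering oxidation (SO3·pyridine, DMSO, Et3N, 0 °C) takes F6 to the aldehyde under base-buffered conditions.

**Further compounds**

F1 | step 9 | (4E,9E)-4,11-dimethyl-8-oxododeca-4,9-dienal | O=CCC/C(C)=C/CCC(=O)/C=C/C(C)C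
F2 | step 9 | racemic (2E,8E)-5-hydroxy-4,4,8-trimethylcycloundeca-2,8-dien-1-one | O=C1/C=C/C(C)(C)C(O)CC/C(C)=C/CC1
F3 | step 9 | (2E,5R,8E)-4,4,8-trimethyl-1-oxocycloundeca-2,8-dien-5-yl (S)-2-methoxy-2-phenylacetate | O=C1/C=C/C(C)(C)[C@H](OC(=O)[C@@H](OC)c2ccccc2)CC/C(C)=C/CC1
F4 | step 9 | (2E,5S,8E)-4,4,8-trimethyl-1-oxocycloundeca-2,8-dien-5-yl (S)-2-methoxy-2-phenylacetate | O=C1/C=C/C(C)(C)[C@@H](OC(=O)[C@@H](OC)c2ccccc2)CC/C(C)=C/CC1
F5 | step 12 | (2E,5R,8E)-1-hydroxy-4,4,8-trimethyl-1-(trimethylsilylmethyl)cycloundeca-2,8-dien-5-yl 4-(tert-butyldimethylsilyloxy)-3-methoxybenzoate (C1 epimers) | C[Si](C)(C)CC1(O)/C=C/C(C)(C)[C@H](OC(=O)c2ccc(O[Si](C)(C)C(C)(C)C)c(OC)c2)CC/C(C)=C/CC1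
F6 | step 8 | (4E,8Z)-8-(tert-butyldimethylsilyloxy)-4,11-dimethyldodeca-4,8,10-trien-1-ol | OCCC/C(C)=C/CC/C(O[Si](C)(C)C(C)(C)C)=C/C=C(C)C
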